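In a closed flask with one overall reaction, target and substrate, bound forms counted, add up to the charge, so a single fraction x of the charge turned into target describes the progress of a run, and its odds x/(1−x) are the convenient measure.

| flask | substrate | free catalyst | time |
|---|---|---|---|
| maple | 0.500 M | 0.0250 M |  |
| ash | 0.200 M | 0.0250 M |  |
| oak | 0.250 M | 0.0250 M |  |
| alder | 0.500 M | 0.0130 M |  |
| elm | 0.170 M | 0.0500 M | 16 min |

- maple run (time / min: [target] / M): 2.0: 0.009; 4.0: 0.002; 6.0: 0.042; 8.0: 0.086; 10: 0.181; 12: 0.339; 14: 0.430; 16: 0.481
- ash run (time / min: [target] / M): 2.0: 0.002; 4.0: 0.009; 6.0: 0.004; 8.0: 0.009; 10: 0.033; 12: 0.042; 14: 0.050; 16: 0.086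
- oak run (time / min: [target] / M): 2.0: 0.008; 4.0: 0.006; 6.0: 0.011; 8.0: 0.021; 10: 0.048; 12: 0.061; 14: 0.093; 16: 0.120
- alder run (time / min: [target] / M): 2.0: 0; 4.0: 0; 6.0: 0.002; 8.0: 0; 10: 0; 12: 0.007; 14: 0.003; 16: 0.014

(readings scatter by 0.007 M)

- apparent order in [substrate] of the starting rate, round the charge of the maple run (the rate where two percent of its substrate have turned into target) (one fixed amount of target, the same in the runs compared)
- apparent order in [free catalyst] of the starting rate, round the charge of the maple run (the rate where two percent of its substrate have turned into target)
- the ash run starts with 0.300 M less of substrate than the maple run, and with no target. Compared where both hold the same amount of substrate, once fifteen percent of what the ash run was charged with has turned into target, is the ash run faster, slower or alike (within a tenth)?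
- target in the elm run at 16 min, as a share of the substrate charged

- Overall: substrate -> target, with free catalyst as catalyst.
- Constant volume, constant temperature.
- The analysis sees a species whether free or bound.
- An order is taken over about fifteen percent of the charge, up and down.

Start with one step: substrate feeding on target (autocatalysis), at a rate k × target × substrate. The odds then grow as exp(k·charge·t). The maple readings at 8.0 min and 12 min give 1.16 /M/min, the feed constant, which is the growth of the log odds per minute per molar of charge. Read the same way, the ash run gives 1.30 /M/min and the oak run 1.05 /M/min. At one fixed amount of target this step has order 1 in substrate and 0 in catalyst. At equal substrate its rate follows target, and the maple run then holds 0.300 M more target than the ash run, so the ash run should be the slower.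

With no target charged, that step makes none, so a seed flow from the catalyst comes next. Running the maple odds back to the start gives a flow of 5.85 × 10⁻⁴ M/min. At the fixed amount of target 0.0100 M, the feed step gives 0.00567 M/min, so the seed flow has a share of 0.0935. With the seed flow taken as independent of substrate, that share pulls the order in substrate towards 0.906.

The alder readings stay within about twice the scatter, so they do not separate a small k from a small seed flow. This reckoning wagers on the small seed flow, with k untouched by catalyst and the flow going as the square of catalyst. The order in catalyst is then 0.187. For the elm run, the ash flow of 8.59 × 10⁻⁴ M/min scaled to the elm catalyst gives seed odds of 0.103. The feed step multiplies these by 23.3, which gives 70.6% of the elm charge as target.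

The forecast differs, with 0.8, 2.3, slower and 99%. From the alder run it concludes: “so the catalyst order is above two”.

The simulation gives 0.90, 0.36, slower and 90.2%.

    free catalyst + substrate ⇌ catalyst-substrate complex, settled at all times (4.930 /M)
    catalyst-substrate complex + free catalyst → target + 2 free catalyst (19.02 /M/min)
    free catalyst + impurity → spent catalyst
    substrate + target → 2 target (1.164 /M/min)

Held fixed, k gives the alder run 0.00567 M/min at the fixed amount of target; the simulated rate there is 0.0057 M/min, against 0.0062 M/min in the maple run. Target feeding on substrate holds the order in catalyst at 0.36: the same flask without that step shows 4.2, and weighted by the seed share that is 0.393. In the elm run, the factor of 23.3 and the simulated 90.2% require seed odds of 0.395.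

All runs stem from a simulated flask on assumed constants.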